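**Retrosynthetic overview**
1. Target 24 ⇐ Mitsunobu esterification with inversion at C6 of the macrocyclic alcohol 22 with tiglic acid.
2. 22 (ten-membered carbocycle, formed last) ⇐ intramolecular Nozaki–Hiyama allylation C6–C7 of the (Z)-enal / 3-(bromomethyl)butenolide 21; this also creates C7 and the exocyclic methylene.
3. 21 (3(2H)-furanone, formed second) ⇐ oxidative dearomatization of the 2-alkynyl-3-methylfuran 18. The furan opens to a cis-enedione (Z-C4=C5, C6 aldehyde, C3 ynone), and gold catalysis closes the furanone onto the C10 carbinol.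
4. 18 ⇐ Sonogashira coupling of 3-methylfuran (through its 2-bromide) with alkyne 12; the butenolide (formed first) ⇐ Pd carbonylative lactonization of the (Z)-iodo allylic alcohol 10.
5. 10 ⇐ chelation-controlled ethynylation (sets C10) of aldol 8 ⇐ Ti-catalysed acetone aldol (sets C8) on the (Z)-iodoenal 4 ⇐ mono-THP butynediol 1.

Assumption: locants C1–C15 follow germacrane numbering (C1 ketone, C3–O–C10 ether bridge, C6 ester carbon, C8 lactone carbon, C11=C13 methylene), and 1 is taken as a catalogue compound (otherwise one step from 2-butyne-1,4-diol and dihydropyran).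

**Step 1**
Reactants: 1 4-(tetrahydro-2H-pyran-2-yloxy)but-2-yn-1-ol; 2 iodine
Product: 3 (2Z)-3-iodo-4-(tetrahydro-2H-pyran-2-yloxy)but-2-en-1-ol
Conditions: NaAlH2(OCH2CH2OMe)2 (1.5 equiv), THF, 0 °C to rt; then I2, THF, −78 to 0 °C
Reagents that add atoms: iodine (II)
Why: Hydroxyl-directed trans-hydroalumination puts H on the proximal and Al on the distal alkyne carbon, and iodinolysis with retention gives the (Z)-vinyl iodide with I cis to the CH2OH that becomes C8.

**Step 2**
Reactants: 3 (2Z)-3-iodo-4-(tetrahydro-2H-pyran-2-yloxy)but-2-en-1-ol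
Product: 4 (2Z)-3-iodo-4-(tetrahydro-2H-pyran-2-yloxy)but-2-enal
Conditions: MnO2 (activated, 15 equiv), CH2Cl2, rt, dark
Reagents that add atoms: none
Why: Allylic oxidation with MnO2 is neutral and heterogeneous, so the Z geometry and the acetal survive.

**Step 3**
Reactants: 4 (2Z)-3-iodo-4-(tetrahydro-2H-pyran-2-yloxy)but-2-enal; 5 2-methoxypropene; 6 water
Product: 8 (4S,5Z)-4,7-dihydroxy-6-iodohept-5-en-2-one, via enol ether adduct 7 (not isolated)
Conditions: Ti(OiPr)4 (10 mol%), binaphthyl Schiff-base ligand from 2-amino-2'-hydroxy-1,1'-binaphthyl and 3-bromo-5-tert-butylsalicylaldehyde (20 mol%, antipode for Si-face addition), 2,6-di-tert-butyl-4-methylpyridine, 2-methoxypropene as solvent, 0 °C; then AcOH/THF/H2O 3:1:1, 40 °C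
Reagents that add atoms: 2-methoxypropene (COC(C)=C); water (O)
Why: Titanium-catalysed enantioselective acetone aldol addition with 2-methoxypropene (Mukaiyama-type ene addition) sets C8 as S under catalyst control, and the acidic work-up hydrolyses the enol ether to the methyl ketone and removes the THP group in the same pot.

**Step 4**
Reactants: 8 (4S,5Z)-4,7-dihydroxy-6-iodohept-5-en-2-one; 9 ethynylmagnesium bromide
Product: 10 (2Z,4S,6S)-2-iodo-6-methyloct-2-en-7-yne-1,4,6-triol
Conditions: HC≡CMgBr (5 equiv), MgBr2·OEt2 (2 equiv), CH2Cl2/THF, −78 to −30 °C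
Reagents that add atoms: ethynylmagnesium bromide (C#C[Mg]Br)
Why: Cram-chelate 1,3-induction: the C8 magnesium alkoxide chelates the ketone in a half-chair with the alkenyl group equatorial, and axial attack of the acetylide gives the 1,3-anti diol, which is the 6S centre (C10 of the target).

**Step 5**
Reactants: 10 (2Z,4S,6S)-2-iodo-6-methyloct-2-en-7-yne-1,4,6-triol; 11 carbon monoxide
Product: 12 (5S)-5-[(2S)-2-hydroxy-2-methylbut-3-yn-1-yl]-3-(hydroxymethyl)furan-2(5H)-one
Conditions: Pd(PPh3)2Cl2 (5 mol%), CO (1 atm), K2CO3 (2 equiv), THF, 40 °C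
Reagents that add atoms: carbon monoxide ([C-]#[O+])
Why: Palladium-catalysed carbonylative lactonization (oxidative addition to C–I, CO insertion, capture of the acylpalladium by the cis allylic hydroxyl) closes the butenolide without touching the C8–O bond, so C8 is retained.

**Step 6**
Reactants: 12 (5S)-5-[(2S)-2-hydroxy-2-methylbut-3-yn-1-yl]-3-(hydroxymethyl)furan-2(5H)-one; 13 3-methylfuran; 14 N-bromosuccinimide
Product: 16 (5S)-5-[(2S)-2-hydroxy-2-methyl-4-(3-methylfuran-2-yl)but-3-yn-1-yl]-3-(hydroxymethyl)furan-2(5H)-one, via 2-bromo-3-methylfuran 15 (not isolated)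
Conditions: 13 (1.5 equiv), NBS (1.5 equiv), DMF, 0 °C, dark; then 12, Pd(PPh3)4 (5 mol%), CuI (10 mol%), iPr2NH, rt to 40 °C
Reagents that add atoms: 3-methylfuran (Cc1ccoc1)
Why: Electrophilic bromination of 3-methylfuran goes to C2 (the α position next to the methyl group), and the crude bromide is used directly in a Sonogashira coupling with the terminal alkyne; no stereocentre is touched.

**Step 7**
Reactants: 16 (5S)-5-[(2S)-2-hydroxy-2-methyl-4-(3-methylfuran-2-yl)but-3-yn-1-yl]-3-(hydroxymethyl)furan-2(5H)-one; 17 tetrabromomethane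
Product: 18 (5S)-3-(bromomethyl)-5-[(2S)-2-hydroxy-2-methyl-4-(3-methylfuran-2-yl)but-3-yn-1-yl]furan-2(5H)-one
Conditions: CBr4 (1.2 equiv), PPh3 (1.2 equiv), CH2Cl2, 0 °C
Reagents that add atoms: tetrabromomethane (BrC(Br)(Br)Br)
Why: Appel reaction; the primary allylic hydroxyl reacts much faster than the hindered tertiary propargylic one.

**Step 8 (key step)**
Reactants: 18 (5S)-3-(bromomethyl)-5-[(2S)-2-hydroxy-2-methyl-4-(3-methylfuran-2-yl)but-3-yn-1-yl]furan-2(5H)-one; 19 dimethyldioxirane; 6 water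
Product: 21 (2Z)-3-[(5S)-5-{[(2S)-4-(bromomethyl)-5-oxo-2,5-dihydrofuran-2-yl]methyl}-5-methyl-4-oxo-4,5-dihydrofuran-2-yl]but-2-enal, via Z-enal ynone 20 (not isolated)
Conditions: DMDO (1.05 equiv), acetone/CH2Cl2, −40 to 0 °C; evaporate; then Ph3PAuNTf2 (5 mol%), toluene with H2O (2 equiv), rt, dark
Reagents that add atoms: dimethyldioxirane (CC1(C)OO1); water (O)
Why: Proposed new method: the furan acts as a masked (Z)-ene-1,4-dione, so dioxirane epoxidation and ring opening give the cis-enedione 20 (the ring fixes the C4=C5 Z geometry and reveals the C6 aldehyde and the C3 ynone), and the silver-free cationic gold catalyst then promotes conjugate hydration of the ynone and cyclodehydration of the C10 hydroxyl onto C3 to form the 3(2H)-furanone with C10 untouched; the closest known reactions are the dioxirane oxidation of furans to cis-enediones and the gold-catalysed cyclization of γ-hydroxy alkynones to 3(2H)-furanones, here joined in one flask as a furan-to-furanone transposition.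

**Step 9**
Reactants: 21 (2Z)-3-[(5S)-5-{[(2S)-4-(bromomethyl)-5-oxo-2,5-dihydrofuran-2-yl]methyl}-5-methyl-4-oxo-4,5-dihydrofuran-2-yl]but-2-enal
Product: 22 (6R,7S,8S,10S)-6-hydroxy-1-oxo-3,10-epoxygermacra-2,4Z,11(13)-trien-12,8-olide
Conditions: CrCl2 (8 equiv), 4 Å molecular sieves, THF, 2 mM by syringe-pump addition, rt; aq NH4Cl at 0 °C
Reagents that add atoms: none
Why: Nozaki–Hiyama allylation (intramolecular Barbier type): the allylchromium adds through its γ-carbon C7 in a six-membered chair transition state on the butenolide face opposite the C9 arm (trans ring fusion as in 24) with the enal substituent equatorial, which predicts the anti adduct (6R alcohol), and the allylic transposition creates the exocyclic methylene.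

**Step 10**
Reactants: 22 (6R,7S,8S,10S)-6-hydroxy-1-oxo-3,10-epoxygermacra-2,4Z,11(13)-trien-12,8-olide; 23 tiglic acid
Product: 24 (6S,7R,8S,10S)-6-[(2E)-2-methylbut-2-enoyloxy]-1-oxo-3,10-epoxygermacra-2,4Z,11(13)-trien-12,8-olide (CNP0293168.2)
Conditions: tiglic acid (4 equiv), PPh3 (4 equiv), DIAD (4 equiv), toluene, 0 °C to rt
Reagents that add atoms: tiglic acid (C/C=C(\C)C(=O)O)
Why: Mitsunobu esterification: SN2 displacement of the allylic oxyphosphonium by tiglate inverts C6 to the required 6S configuration and installs the (E)-ester in the same operation (C7 changes descriptor from S to R only through CIP priorities, not in space).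

**Compound list**
1 | 4-(tetrahydro-2H-pyran-2-yloxy)but-2-yn-1-ol (acetal carbon racemic) | OCC#CCOC1CCCCO1 | starting material
2 | iodine | II | starting material
3 | (2Z)-3-iodo-4-(tetrahydro-2H-pyran-2-yloxy)but-2-en-1-ol | OC/C=C(\I)COC1CCCCO1 | intermediate
4 | (2Z)-3-iodo-4-(tetrahydro-2H-pyran-2-yloxy)but-2-enal | O=C/C=C(\I)COC1CCCCO1 | intermediate
5 | 2-methoxypropene | COC(C)=C | starting material
6 | water | O | starting material
7 | (4S,5Z)-6-iodo-2-methoxy-7-(tetrahydro-2H-pyran-2-yloxy)hepta-1,5-dien-4-ol (enol ether adduct) | C=C(OC)C[C@H](O)/C=C(\I)COC1CCCCO1 | intermediate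
8 | (4S,5Z)-4,7-dihydroxy-6-iodohept-5-en-2-one | CC(=O)C[C@H](O)/C=C(\I)CO | intermediate
9 | ethynylmagnesium bromide | C#C[Mg]Br | starting material
10 | (2Z,4S,6S)-2-iodo-6-methyloct-2-en-7-yne-1,4,6-triol | C#C[C@@](C)(O)C[C@H](O)/C=C(\I)CO | intermediate
11 | carbon monoxide | [C-]#[O+] | starting material
12 | (5S)-5-[(2S)-2-hydroxy-2-methylbut-3-yn-1-yl]-3-(hydroxymethyl)furan-2(5H)-one | C#C[C@@](C)(O)C[C@@H]1OC(=O)C(CO)=C1 | intermediate
13 | 3-methylfuran | Cc1ccoc1 | starting material
14 | N-bromosuccinimide | O=C1CCC(=O)N1Br | starting material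
15 | 2-bromo-3-methylfuran | Cc1ccoc1Br | intermediate
16 | (5S)-5-[(2S)-2-hydroxy-2-methyl-4-(3-methylfuran-2-yl)but-3-yn-1-yl]-3-(hydroxymethyl)furan-2(5H)-one | Cc1ccoc1C#C[C@@](C)(O)C[C@@H]1OC(=O)C(CO)=C1 | intermediate
17 | tetrabromomethane | BrC(Br)(Br)Br | starting material
18 | (5S)-3-(bromomethyl)-5-[(2S)-2-hydroxy-2-methyl-4-(3-methylfuran-2-yl)but-3-yn-1-yl]furan-2(5H)-one | Cc1ccoc1C#C[C@@](C)(O)C[C@@H]1OC(=O)C(CBr)=C1 | intermediate
19 | dimethyldioxirane | CC1(C)OO1 | starting material
20 | (2Z,7S)-8-[(2S)-4-(bromomethyl)-5-oxo-2,5-dihydrofuran-2-yl]-7-hydroxy-3,7-dimethyl-4-oxooct-2-en-5-ynal (Z-enal ynone) | O=C/C=C(C)\C(=O)C#C[C@@](C)(O)C[C@@H]1OC(=O)C(CBr)=C1 | intermediate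
21 | (2Z)-3-[(5S)-5-{[(2S)-4-(bromomethyl)-5-oxo-2,5-dihydrofuran-2-yl]methyl}-5-methyl-4-oxo-4,5-dihydrofuran-2-yl]but-2-enal | O=C/C=C(C)\C1=CC(=O)[C@](C)(C[C@@H]2OC(=O)C(CBr)=C2)O1 | intermediate
22 | (6R,7S,8S,10S)-6-hydroxy-1-oxo-3,10-epoxygermacra-2,4Z,11(13)-trien-12,8-olide | C=C1C(=O)O[C@H]2C[C@]3(C)OC(=CC3=O)/C(C)=C\[C@@H](O)[C@H]12 | intermediate
23 | tiglic acid, (2E)-2-methylbut-2-enoic acid | C/C=C(\C)C(=O)O | starting material
24 | (6S,7R,8S,10S)-6-[(2E)-2-methylbut-2-enoyloxy]-1-oxo-3,10-epoxygermacra-2,4Z,11(13)-trien-12,8-olide | C=C1C(=O)O[C@H]2C[C@]3(C)OC(=CC3=O)/C(C)=C\[C@H](OC(=O)/C(C)=C/C)[C@H]12 | target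

**Step count and risks**
Total steps: 10. Longest linear sequence: 10 (1 to 24); 3-methylfuran 13 joins in step 6 without a separate step.

Most likely to fail, first: step 8. The allylic bromide, the ynone and the (Z)-enal must coexist through the oxidation and the gold step, and the enal can isomerise. The fallback moves the dearomatization one stage earlier so that no bromide is present, which also allows silver-activated gold or AuCl3. It sets out from 16: DMDO gives the Z-enal ynone diol F1 (not isolated), and gold catalysis gives the hydroxymethyl furanone enal F2. MsCl and Et3N at −30 °C then give the allylic mesylate F3 (aldehyde-tolerant, unlike the Appel conditions), and LiBr in acetone converts it into 21, where the route resumes.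

Second: step 9. The closed chromium transition state may give poor ring closure or the wrong facial sense at C6/C7, and the C6 chromium alkoxide could translactonize. The fallback replaces the allylmetal by an allylsilane and closes the ring through an open, Lewis-acid-activated transition state (Hosomi–Sakurai), which is expected to be syn-selective. It sets out from 18: Me3SiSiMe3 with Pd2(dba)3 gives the allylsilane F4; DMDO gives the Z-enal ynone silane F5 (not isolated), and Ph3PAuNTf2 gives the furanone enal allylsilane F6. BF3·OEt2 in CH2Cl2 at −78 °C under high dilution should then give the 6S alcohol F7 directly, and tigloyl chloride, Et3N and DMAP convert it into 24 without any inversion.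

Third: step 10. Mitsunobu inversion of a hindered allylic alcohol inside the macrocycle can give elimination or retention. The fallback is a redox inversion under reagent control. It sets out from 22: Dess–Martin periodinane buffered with NaHCO3 gives the C6 ketone F8, which is reduced at once at −40 °C with (S)-2-methyl-CBS-oxazaborolidine and BH3·SMe2 (predicted sense if the alkenyl arm is the large group) to the 6S alcohol F7. Acylation with tigloyl chloride, Et3N and DMAP returns to the route at 24.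

A lesser risk is the diastereoselectivity of step 4; the C10 epimers of triol 10 should be separable by chromatography.

**Further compounds**
F1 | step 8 | (2Z,7S)-7-hydroxy-8-[(2S)-4-(hydroxymethyl)-5-oxo-2,5-dihydrofuran-2-yl]-3,7-dimethyl-4-oxooct-2-en-5-ynal | O=C/C=C(C)\C(=O)C#C[C@@](C)(O)C[C@@H]1OC(=O)C(CO)=C1
F2 | step 8 | (2Z)-3-[(5S)-5-{[(2S)-4-(hydroxymethyl)-5-oxo-2,5-dihydrofuran-2-yl]methyl}-5-methyl-4-oxo-4,5-dihydrofuran-2-yl]but-2-enal | O=C/C=C(C)\C1=CC(=O)[C@](C)(C[C@@H]2OC(=O)C(CO)=C2)O1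
F3 | step 8 | [(5S)-5-{[(2S)-2-methyl-3-oxo-5-[(2Z)-4-oxobut-2-en-2-yl]-2,3-dihydrofuran-2-yl]methyl}-2-oxo-2,5-dihydrofuran-3-yl]methyl methanesulfonate | O=C/C=C(C)\C1=CC(=O)[C@](C)(C[C@@H]2OC(=O)C(COS(C)(=O)=O)=C2)O1
F4 | step 9 | (5S)-5-[(2S)-2-hydroxy-2-methyl-4-(3-methylfuran-2-yl)but-3-yn-1-yl]-3-[(trimethylsilyl)methyl]furan-2(5H)-one | Cc1ccoc1C#C[C@@](C)(O)C[C@@H]1OC(=O)C(C[Si](C)(C)C)=C1
F5 | step 9 | (2Z,7S)-7-hydroxy-3,7-dimethyl-4-oxo-8-{(2S)-5-oxo-4-[(trimethylsilyl)methyl]-2,5-dihydrofuran-2-yl}oct-2-en-5-ynal | O=C/C=C(C)\C(=O)C#C[C@@](C)(O)C[C@@H]1OC(=O)C(C[Si](C)(C)C)=C1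
F6 | step 9 | (2Z)-3-[(5S)-5-methyl-4-oxo-5-({(2S)-5-oxo-4-[(trimethylsilyl)methyl]-2,5-dihydrofuran-2-yl}methyl)-4,5-dihydrofuran-2-yl]but-2-enal | O=C/C=C(C)\C1=CC(=O)[C@](C)(C[C@@H]2OC(=O)C(C[Si](C)(C)C)=C2)O1
F7 | step 9 | (6S,7S,8S,10S)-6-hydroxy-1-oxo-3,10-epoxygermacra-2,4Z,11(13)-trien-12,8-olide | C=C1C(=O)O[C@H]2C[C@]3(C)OC(=CC3=O)/C(C)=C\[C@H](O)[C@H]12
F8 | step 10 | (7R,8S,10S)-1,6-dioxo-3,10-epoxygermacra-2,4Z,11(13)-trien-12,8-olide | C=C1C(=O)O[C@H]2C[C@]3(C)OC(=CC3=O)/C(C)=C\C(=O)[C@H]12
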